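## The problem

The target is a cembranolide built on a 14-membered carbocycle, numbered C1–C14 here. A trans-fused α-methylene-γ-lactone spans C1–C2 (C15 carries the exocyclic methylene C17, C16 is the carbonyl, the ring oxygen sits on C2). Two (E)-trisubstituted alkenes, C3=C4 and C7=C8, carry the methyls C18 and C19; a trisubstituted epoxide C11–C12 carries methyl C20; C13 bears an acetate. No rigid ring fusion helps: the macrocycle has to be closed from an open chain, and each trisubstituted alkene needs defined geometry.

The five stereocentres (1R,2S,11R,12S,13S) form two groups. Within C11/C12/C13, a free C13 hydroxyl can direct epoxidation of an (E)-C11=C12 alkene, but only in the erythro sense, while the target acetate is threo to the epoxide oxygen. C13 must therefore be carried as its epimer (13R) and inverted at the end. C13 and C1 are 1,3-related across a flexible chain, so they are set independently, by a reagent and by an auxiliary; only C2 is left to control by its neighbour C1.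

The fragile groups are the α-methylene lactone (a Michael acceptor that will not tolerate enolates, hydrides or low-valent metals), the allylic C2–O bond (ionisable by acid), the epoxide next to an oxygenated carbon, and the acetate. They have to appear late, in that order.

The feature that makes the key step possible is the oxygen-bearing C2 attached directly to C3 of the (E)-C3=C4 alkene, whose far carbon C4 carries C18. This is the retron of joining an aldehyde (C2), a terminal alkyne (C3≡C4) and a methyl group (C18) in one event. In addition, C6–C13 with C19 and C20 maps onto a geranyl unit oxidised at its terminal (E)-methyl group.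

## Retrosynthesis

**C13–O bond (27 ⇒ 26).** The acetate is removed with inversion, giving epoxy alcohol 26 with the 13R carbinol. Acetylating a 13S alcohol with retention would require the threo epoxy alcohol, which a directed epoxidation does not give. The forward reaction must be an SN2 displacement by acetate at a carbinol flanked by the fully substituted C12, without opening the epoxide.

**C11–O and C12–O bonds (26 ⇒ 25).** The epoxide is traced to triene alcohol 25. Only C11=C12 is allylic to a free hydroxyl, so a hydroxyl-directed epoxidation selects one of three trisubstituted alkenes and sets two stereocentres from C13. Epoxidising in the open chain would force the epoxide through organometallic, nickel and enolate steps. The forward step must be erythro-selective.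

**C15=C17 bond and silyl ether (25 ⇒ 24 ⇒ 22 ⇒ 21).** Desilylation leads back to 24, and the exocyclic methylene is cut to the saturated lactone 21 via Mannich base 22. Carrying the Michael acceptor through the ring closure is excluded, because it would compete as a π-acceptor for nickel. The forward sequence needs regioselective enolisation at C15, the only enolisable site.

**Lactone C16–O bond (21 ⇒ 20).** Opening the lactone gives hydroxy tert-butyl ester 20. The lactone cannot exist earlier, since C2 is an aldehyde carbon until the ring is closed. The forward step must be an acyl transfer that leaves the allylic C2–O bond intact, so the configuration at C2 is carried over unchanged.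

**C2–C3 and C4–C18 bonds (20 ⇒ 18 + 19).** This is the key cut: the macrocycle opens to ynal 18 and dimethylzinc 19. Cutting C2–C3 alone would require a preformed 2-methylalkenyl halide. Cutting C3=C4 by olefination or metathesis would give poor (E)-control for a trisubstituted macrocyclic alkene. The three-component cut delivers the ring, the alkene geometry, C18 and the C2 carbinol together, and 18 is a simple chain with two stereocentres. The forward reaction must bond C2 to the terminal alkyne carbon, add methyl syn, close in the endo mode, and select one face of the aldehyde under the influence of C1.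

**C1–C15 bond (18 ⇒ 17 ⇒ 16 ⇒ 14 + 15; 14 ⇒ 11 + 12).** The aldehyde is traced through alcohol 17 to imide 16, which is cut at C1–C15 to acyl oxazolidinone 14 and tert-butyl bromoacetate 15. Imide 14 comes from acid 11 and auxiliary 12. Auxiliary control sets C1 independently of the distant C13, which a substrate-controlled 1,3-induction could not be trusted to do. Acid 11 has a single stereocentre.

**C13–C14 bond (11 ⇒ 10 ⇒ 8 ⇒ 7 ⇒ 5).** The acid is traced through alcohol 10 and silyl ether 8 to homoallylic alcohol 7, which is cut at C13–C14 to enal 5. An asymmetric allylation sets C13, and the allyl group supplies C14, C1 and C2 once its terminal alkene is hydrated anti-Markovnikov and oxidised. An aldol cut at the same bond would place a carbonyl on C1, where none is wanted.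

**C5–C6 bond and C13 oxidation (5 ⇒ 3 ⇒ 1 + 2).** The enal comes from dienyne 3 by allylic oxidation of the terminal (E)-methyl group, and 3 from silylpropyne 1 and geranyl bromide 2 by propargylic alkylation. The geranyl unit provides C6–C13 with both (E)-alkenes and methyls C19 and C20 already in place.

## Roads not taken

**Alternative 1: Diels–Alder template for C13/C1/C2.** The cut is at C1–C2 and C13–C14, made as ring bonds of a cyclohexene. An endo Diels–Alder reaction of (1E,3E)-4-acetoxy-3-methyl-1-silyloxybutadiene A1 with methyl vinyl ketone A2 would give the all-cis cyclohexene A3. The catalyst is the oxazaborolidinium salt made from α,α-diphenylprolinol of the handedness required for A3, o-tolylboronic acid and HNTf2. The extra ring bond C3–C12 would later be cleaved to a C12 methyl ketone and a C3 aldehyde.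

- Merits: one catalytic step fixes three stereocentres with relative and absolute control on a rigid ring, from very cheap materials.
- Weak points for this target:
  - In A3 the acetyl-bearing carbon (future C1) has the target configuration, but the silyloxy carbon (future C2) is cis to it. The trans lactone needs the opposite arrangement, so C2 would have to be inverted on lactonisation. C13 still needs the same late inversion as in the chosen plan.
  - After ring cleavage, both C3=C4 and C11=C12 must be made by olefination. One of these is on a methyl ketone next to an oxygenated stereocentre, where (E)-selectivity is poor and β-elimination threatens.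
  - The macrocycle still has to be closed, and the acetyl group must be converted into the three-carbon methylene lactone unit.
- Comparison: this road is better in the security of the C1/C2/C13 triad, since the chosen plan leaves C2 to substrate control during a ring closure. Against that, the chosen plan takes two alkenes ready-made from the geranyl unit and makes the third alkene, the ring and C2 in one step, so it is much shorter.

**Alternative 2: carbonylative lactone annulation.** The cut is at C16–O and C15–C16, with carbon monoxide as C16. PdCl2/SnCl2/PPh3 under CO would convert the macrocyclic trans-2-ethynyl alcohol A4 into the α-methylene lactone A5, which is the same compound as 24.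

- Merits: lactone and exocyclic methylene arise in one step without strong base, where the chosen plan uses steps 12–14. The endgame from A5 is identical.
- Weak points:
  - The step does not address the 14-membered ring. A4 must still be assembled and closed, now with a terminal ethynyl group on C1 that would interfere with any alkyne-based ring closure.
  - C1 becomes a propargylic stereocentre that must be set trans to the C2 hydroxyl.
  - The carbonylation exposes an allylic alcohol and a silyl ether to a Lewis-acidic tin–palladium mixture, CO pressure and heat. Ionisation at C2 to a π-allyl species is a real risk.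
- Comparison: in step economy at the lactone this road is better. The chosen plan sets against it a ring closure that also creates C3=C4 and C2, and a lactone side chain installed by a very reliable auxiliary alkylation.

**Alternative 3: alkyne metathesis at C11–C12, then trans-hydrostannation.** The cut is at C11–C12, formed as an alkyne. The molybdenum alkylidyne [(4-MeOC6H4)C≡Mo(OSiPh3)3] would close the 14-membered cycloalkyne A6 from two methyl-capped alkynes. After desilylation, the propargylic hydroxyl would direct a trans-hydrostannation ([Cp*RuCl]4, Bu3SnH), and a methyl-for-tin exchange would give the (E)-C11=C12 alkene with C20.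

- Merits: this ring closure is the best precedented of the four for 14-membered rings, has no E/Z issue at closure, uses a tolerant catalyst and is convergent. In precedent it is clearly stronger than the chosen key step.
- Weak points:
  - Three further steps are needed to reach the stage of 25.
  - The methylene lactone already present in A6 must survive tin hydride and the copper/palladium methylation.
  - The geranyl shortcut is lost, because C11–C12 must enter as a capped alkyne. C3=C4, C7=C8 and the lactone stereocentres all need separate construction.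
- Comparison: the ring closure is safer, but the route is longer. The chosen plan sets against it higher bond economy (ring, (E)-alkene, C18 and carbinol in one operation) and a known chromium-mediated closure held in reserve.

Key step: step 11

Remark: geranyl bromide (2) is taken as the commercial form of the geraniol-derived C10 unit. Lithiated, enolate and alkoxide species are treated as salts of the numbered compounds and are not numbered separately. Atom numbers C1–C20 are those defined in the first section.

## Steps

Step 1
Reactants: 1 1-(trimethylsilyl)propyne; 2 geranyl bromide [(2E)-1-bromo-3,7-dimethylocta-2,6-diene]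
Product: 3 (5E)-6,10-dimethyl-1-(trimethylsilyl)undeca-5,9-dien-1-yne
Conditions: n-BuLi, THF, −78 → −20 °C; then 2, −78 °C → rt
Reagents that add atoms: none
Why: Propargylic lithiation of the silylpropyne and SN2 alkylation of the primary allylic bromide form C5–C6; the silyl group directs alkylation to the propargylic rather than the allenic position, and the (E)-alkene of the geranyl unit is not touched.

Step 2
Reactants: 3 (5E)-6,10-dimethyl-1-(trimethylsilyl)undeca-5,9-dien-1-yne
Product: 5 (2E,6E)-2,6-dimethyl-11-(trimethylsilyl)undeca-2,6-dien-10-ynal, via allylic alcohol 4 (not isolated)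
Conditions: SeO2 (cat.), t-BuOOH, salicylic acid (cat.), CH2Cl2, 0 °C → rt; crude mixture then MnO2, CH2Cl2, rt
Reagents that add atoms: tert-butyl hydroperoxide, CC(C)(C)OO; selenium dioxide, O=[Se]=O (relays the oxygen)
Why: Selenium dioxide allylic oxidation (ene reaction, then [2,3]-sigmatropic shift) attacks the (E)-methyl group of the terminal, most accessible trisubstituted alkene, so C13 is oxidised with the C11=C12 geometry kept; MnO2 then converts the allylic alcohol, together with any aldehyde already formed, into the single enal 5.

Step 3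
Reactants: 5 (2E,6E)-2,6-dimethyl-11-(trimethylsilyl)undeca-2,6-dien-10-ynal
Product: 7 (4R,5E,9E)-5,9-dimethyl-14-(trimethylsilyl)tetradeca-1,5,9-trien-13-yn-4-ol, via diisopinocampheylborinate 6 (not isolated)
Conditions: (+)-Ipc2BOMe [from (−)-α-pinene], allylMgBr, Et2O, 0 °C → rt; then 5, −78 °C; then NaBO3·4H2O, THF/H2O, rt
Reagents that add atoms: allylmagnesium bromide, C=CC[Mg]Br; (+)-B-methoxydiisopinocampheylborane, COB([C@H]1C[C@H]2C[C@@H]([C@@H]1C)C2(C)C)[C@H]1C[C@H]2C[C@@H]([C@@H]1C)C2(C)C (its boron and terpene groups stay only in 6)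
Why: Brown allylation: the B-allyldiisopinocampheylborane formed in the flask (the antipode that converts benzaldehyde into (R)-1-phenylbut-3-en-1-ol) adds through a chair six-membered transition state to the Re face of the enal, forming C13–C14 and setting C13 as R; the mild perborate work-up frees the alcohol without cleaving the alkynylsilane.

Step 4
Reactants: 7 (4R,5E,9E)-5,9-dimethyl-14-(trimethylsilyl)tetradeca-1,5,9-trien-13-yn-4-ol
Product: 8 (4R,5E,9E)-4-(tert-butyldimethylsilyloxy)-5,9-dimethyl-14-(trimethylsilyl)tetradeca-1,5,9-trien-13-yne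
Conditions: TBSCl, imidazole, DMF, rt
Reagents that add atoms: tert-butyldimethylsilyl chloride, CC(C)(C)[Si](C)(C)Cl
Why: Standard silylation of a secondary allylic alcohol; the ether shields the C13 oxygen from borane, enolate, organozinc and alkoxide reagents until step 15.

Step 5
Reactants: 8 (4R,5E,9E)-4-(tert-butyldimethylsilyloxy)-5,9-dimethyl-14-(trimethylsilyl)tetradeca-1,5,9-trien-13-yne
Product: 10 (4R,5E,9E)-4-(tert-butyldimethylsilyloxy)-5,9-dimethyltetradeca-5,9-dien-13-yn-1-ol, via B-alkyl-9-borabicyclononane 9 (not isolated)
Conditions: 9-BBN, THF, 0 °C → rt; then MeOH, 3 M NaOH (aq.), 30% H2O2, 0 °C → rt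
Reagents that add atoms: hydrogen peroxide, OO; 9-borabicyclo[3.3.1]nonane, B1C2CCCC1CCC2 (stays only in 9)
Why: Anti-Markovnikov hydroboration–oxidation: the bulky borane reacts with the monosubstituted alkene far faster than with the trisubstituted alkenes or the silyl-capped alkyne and puts oxygen on the future C2; the methanolic hydroxide of the oxidative work-up also removes the alkynyl silyl group (base-induced protodesilylation), which has done its job once the borane is consumed.

Step 6
Reactants: 10 (4R,5E,9E)-4-(tert-butyldimethylsilyloxy)-5,9-dimethyltetradeca-5,9-dien-13-yn-1-ol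
Product: 11 (4R,5E,9E)-4-(tert-butyldimethylsilyloxy)-5,9-dimethyltetradeca-5,9-dien-13-ynoic acid
Conditions: 2,2,6,6-tetramethylpiperidin-1-oxyl (TEMPO, cat.), PhI(OAc)2, MeCN/H2O, rt
Reagents that add atoms: water, O
Why: Oxoammonium-mediated oxidation of the primary alcohol to the aldehyde, whose hydrate is oxidised further to the acid; these conditions are known to spare trisubstituted alkenes, terminal alkynes and silyl ethers.

Step 7
Reactants: 11 (4R,5E,9E)-4-(tert-butyldimethylsilyloxy)-5,9-dimethyltetradeca-5,9-dien-13-ynoic acid; 12 (S)-4-benzyl-2-oxazolidinone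
Product: 14 (S)-4-benzyl-3-[(4R,5E,9E)-4-(tert-butyldimethylsilyloxy)-5,9-dimethyltetradeca-5,9-dien-13-ynoyl]oxazolidin-2-one, via mixed pivalic anhydride 13 (not isolated)
Conditions: PivCl, Et3N, THF, −20 °C; then LiCl, 12, −20 °C → rt
Reagents that add atoms: pivaloyl chloride, CC(C)(C)C(=O)Cl (stays only in 13)
Why: N-Acylation of the oxazolidinone through the mixed anhydride, which is attacked at its less hindered acyl carbon; this attaches the auxiliary that controls C1.

Step 8
Reactants: 14 (S)-4-benzyl-3-[(4R,5E,9E)-4-(tert-butyldimethylsilyloxy)-5,9-dimethyltetradeca-5,9-dien-13-ynoyl]oxazolidin-2-one; 15 tert-butyl bromoacetate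
Product: 16 tert-butyl (3R,5R,6E,10E)-3-{[(4S)-4-benzyl-2-oxooxazolidin-3-yl]carbonyl}-5-(tert-butyldimethylsilyloxy)-6,10-dimethylpentadeca-6,10-dien-14-ynoate
Conditions: NaN(SiMe3)2 (1.05 equiv), THF, −78 °C; then 15, −78 → −40 °C
Reagents that add atoms: none
Why: Evans alkylation: the chelated (Z)-sodium enolate is alkylated on the face away from the benzyl group, forming C1–C15 and setting C1 as R; with one equivalent of base only the imide, far more acidic than the alkyne C–H, is deprotonated.

Step 9
Reactants: 16 tert-butyl (3R,5R,6E,10E)-3-{[(4S)-4-benzyl-2-oxooxazolidin-3-yl]carbonyl}-5-(tert-butyldimethylsilyloxy)-6,10-dimethylpentadeca-6,10-dien-14-ynoate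
Product: 17 tert-butyl (3R,5R,6E,10E)-5-(tert-butyldimethylsilyloxy)-3-(hydroxymethyl)-6,10-dimethylpentadeca-6,10-dien-14-ynoate
Conditions: LiBH4, MeOH (1 equiv), THF, 0 °C
Reagents that add atoms: none
Why: Reductive removal of the auxiliary: the borohydride reduces the activated imide carbonyl to the primary alcohol (future C2) much faster than the hindered tert-butyl ester, and the oxazolidinone is released for recovery; the low temperature should keep the hydroxy ester from lactonising.

Step 10
Reactants: 17 tert-butyl (3R,5R,6E,10E)-5-(tert-butyldimethylsilyloxy)-3-(hydroxymethyl)-6,10-dimethylpentadeca-6,10-dien-14-ynoate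
Product: 18 tert-butyl (3R,5R,6E,10E)-5-(tert-butyldimethylsilyloxy)-3-formyl-6,10-dimethylpentadeca-6,10-dien-14-ynoate
Conditions: Dess–Martin periodinane, NaHCO3, CH2Cl2, 0 °C → rt
Reagents that add atoms: none
Why: Buffered Dess–Martin oxidation gives the aldehyde under non-basic conditions, so the α-stereocentre C1 should not epimerise; 18 is used at once.

Step 11
Reactants: 18 tert-butyl (3R,5R,6E,10E)-5-(tert-butyldimethylsilyloxy)-3-formyl-6,10-dimethylpentadeca-6,10-dien-14-ynoate; 19 dimethylzinc
Product: 20 tert-butyl 2-[(1R,2R,3E,7E,11E,13R)-13-(tert-butyldimethylsilyloxy)-2-hydroxy-4,8,12-trimethylcyclotetradeca-3,7,11-trien-1-yl]acetate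
Conditions: Ni(cod)2 (20 mol %), IMes [1,3-bis(2,4,6-trimethylphenyl)imidazol-2-ylidene] (20 mol %), Me2Zn (3 equiv), THF, rt; 18 added by syringe pump over 8 h (final 0.005 M); then NH4Cl (aq.)
Reagents that add atoms: none
Why: Proposed new method: zerovalent nickel carrying one carbene ligand should bind the aldehyde and the terminal alkyne of 18 and couple them oxidatively to an oxanickelacyclopentene in which C2 is bonded to the unsubstituted alkyne carbon C3; Me2Zn, held at the nickel-bound oxygen, then transfers methyl to nickel, and C(sp2)–CH3 reductive elimination puts C18 on C4 and returns zerovalent nickel. The closest known reaction types are the nickel-catalysed alkylative coupling of ynals (and of separate aldehydes and alkynes) with organozincs, which gives small rings or open-chain allylic alcohols, and the nickel–carbene reductive macrocyclisation of ynals with a silane; methyl transfer has not been used to close a large ring. The 14-membered ring closes in the endo mode (14-endo-dig, both alkyne carbons ending in the ring), because a small carbene ligand and a terminal alkyne favour C–C bonding at the CH terminus. Syn addition of C2 and methyl across the alkyne fixes the (E)-C3=C4 geometry. The new C2 stereocentre is controlled by C1: in the Felkin–Anh arrangement the ring-forming C14 arm lies anti to the incoming alkenyl carbon and the CH2CO2t-Bu arm sits gauche to the carbonyl oxygen, which leads to the 2R carbinol needed for the trans lactone. Chemoselectivity rests on the absence of other good π-acceptors (trisubstituted alkenes, saturated ester), on the lack of β-hydrogens in Me2Zn (no reductive pathway), and on slow addition at high dilution, which keeps the ynal too dilute for alkyne oligomerisation.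

Step 12
Reactants: 20 tert-butyl 2-[(1R,2R,3E,7E,11E,13R)-13-(tert-butyldimethylsilyloxy)-2-hydroxy-4,8,12-trimethylcyclotetradeca-3,7,11-trien-1-yl]acetate
Product: 21 {(1R,2R,3E,7E,11E,13R)-13-(tert-butyldimethylsilyloxy)-2-hydroxy-4,8,12-trimethylcyclotetradeca-3,7,11-trien-1-yl}acetic acid γ-lactone (trans-fused)
Conditions: KOt-Bu (0.2 equiv), THF, 0 °C → rt
Reagents that add atoms: none
Why: Alkoxide-induced lactonisation (intramolecular transesterification, 5-exo-trig): the C2 alkoxide attacks the ester carbonyl C16 and expels tert-butoxide, which carries the chain; the C2–O bond is never broken, so the configuration from step 11 passes unchanged into the trans ring fusion, and the ionisable allylic carbinol never meets acid.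

Step 13
Reactants: 21 {(1R,2R,3E,7E,11E,13R)-13-(tert-butyldimethylsilyloxy)-2-hydroxy-4,8,12-trimethylcyclotetradeca-3,7,11-trien-1-yl}acetic acid γ-lactone (trans-fused)
Product: 22 (15S)-15-[(dimethylamino)methyl] derivative of lactone 21 (CH2NMe2 on the lactone α-carbon C15, trans to the C1–C14 bond)
Conditions: LiN(i-Pr)2, THF, −78 °C; then CH2=NMe2+ I− (Eschenmoser's salt), −78 °C → rt
Reagents that add atoms: N,N-dimethylmethyleneiminium iodide (Eschenmoser's salt), C=[N+](C)C.[I-]
Why: Mannich reaction of the lactone lithium enolate: C15 is the only enolisable position, and the iminium ion should add C17 anti to the C1 ring bond; the configuration created at C15 is of no consequence because it is removed in step 14.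

Step 14
Reactants: 22 (15S)-15-[(dimethylamino)methyl] derivative of lactone 21
Product: 24 2-{(1R,2S,3E,7E,11E,13R)-13-(tert-butyldimethylsilyloxy)-2-hydroxy-4,8,12-trimethylcyclotetradeca-3,7,11-trien-1-yl}acrylic acid γ-lactone (trans-fused α-methylene lactone), via trimethylammonium iodide 23 (not isolated)
Conditions: MeI, THF, rt; then NaHCO3 (aq.), EtOAc, rt
Reagents that add atoms: iodomethane, CI (stays only in 23)
Why: N-Methylation turns the amine into a leaving group, and mild base effects E1cB elimination to the exocyclic C15=C17 alkene; bicarbonate is too weak to add to the new Michael acceptor or to open the lactone.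

Step 15
Reactants: 24 2-{(1R,2S,3E,7E,11E,13R)-13-(tert-butyldimethylsilyloxy)-2-hydroxy-4,8,12-trimethylcyclotetradeca-3,7,11-trien-1-yl}acrylic acid γ-lactone
Product: 25 2-{(1R,2S,3E,7E,11E,13R)-2,13-dihydroxy-4,8,12-trimethylcyclotetradeca-3,7,11-trien-1-yl}acrylic acid γ-lactone (lactone to the C2 oxygen, C13 hydroxyl free)
Conditions: HF·pyridine, pyridine, THF, 0 °C → rt
Reagents that add atoms: none
Why: Buffered fluoride-mediated desilylation frees the C13 allylic alcohol; a non-basic fluoride source is chosen because the α-methylene lactone would not tolerate basic fluoride.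

Step 16
Reactants: 25 2-{(1R,2S,3E,7E,11E,13R)-2,13-dihydroxy-4,8,12-trimethylcyclotetradeca-3,7,11-trien-1-yl}acrylic acid γ-lactone
Product: 26 2-{(1R,2S,3E,7E,11R,12R,13R)-11,12-epoxy-2,13-dihydroxy-4,8,12-trimethylcyclotetradeca-3,7-dien-1-yl}acrylic acid γ-lactone (lactone to the C2 oxygen; erythro epoxy alcohol)
Conditions: VO(acac)2 (5 mol %), t-BuOOH, CH2Cl2, 0 °C
Reagents that add atoms: tert-butyl hydroperoxide, CC(C)(C)OO
Why: Hydroxyl-directed vanadium-catalysed epoxidation: only C11=C12 is allylic to a free hydroxyl, so it alone should be epoxidised; oxygen is delivered from the vanadate ester in the conformation that keeps C14 away from the C20 methyl group (allylic 1,2-strain), which gives the erythro epoxy alcohol, 11R,12R from the 13R carbinol, with the (E) geometry carried into the cis relation of C10 and C20.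

Step 17
Reactants: 26 2-{(1R,2S,3E,7E,11R,12R,13R)-11,12-epoxy-2,13-dihydroxy-4,8,12-trimethylcyclotetradeca-3,7-dien-1-yl}acrylic acid γ-lactone
Product: 27 2-{(1R,2S,3E,7E,11R,12S,13S)-13-acetoxy-11,12-epoxy-2-hydroxy-4,8,12-trimethylcyclotetradeca-3,7-dien-1-yl}acrylic acid γ-lactone (trans-fused; the target CNP0146076.5)
Conditions: PPh3, diisopropyl azodicarboxylate, AcOH, toluene, 0 °C → rt
Reagents that add atoms: acetic acid, CC(=O)O
Why: Mitsunobu reaction: the alkoxyphosphonium ion formed at C13 is displaced by acetate with inversion (SN2), turning the 13R alcohol into the 13S acetate in one operation; phosphine and azodicarboxylate are premixed so that little free phosphine meets the methylene lactone.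

## Compound list

1 | 1-(trimethylsilyl)propyne | CC#C[Si](C)(C)C | starting material
2 | geranyl bromide, (2E)-1-bromo-3,7-dimethylocta-2,6-diene | CC(C)=CCC/C(C)=C/CBr | starting material
3 | (5E)-6,10-dimethyl-1-(trimethylsilyl)undeca-5,9-dien-1-yne | C[Si](C)(C)C#CCC/C=C(\C)CCC=C(C)C | intermediate
4 | (2E,6E)-2,6-dimethyl-11-(trimethylsilyl)undeca-2,6-dien-10-yn-1-ol | OC/C(C)=C/CC/C(C)=C/CCC#C[Si](C)(C)C | intermediate
5 | (2E,6E)-2,6-dimethyl-11-(trimethylsilyl)undeca-2,6-dien-10-ynal | O=C/C(C)=C/CC/C(C)=C/CCC#C[Si](C)(C)C | intermediate
6 | (4R,5E,9E)-5,9-dimethyl-14-(trimethylsilyl)tetradeca-1,5,9-trien-13-yn-4-yl bis[(1S,2R,3S,5S)-isopinocampheyl]borinate | C=CC[C@@H](OB([C@H]1C[C@H]2C[C@@H]([C@@H]1C)C2(C)C)[C@H]1C[C@H]2C[C@@H]([C@@H]1C)C2(C)C)/C(C)=C/CC/C(C)=C/CCC#C[Si](C)(C)C | intermediate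
7 | (4R,5E,9E)-5,9-dimethyl-14-(trimethylsilyl)tetradeca-1,5,9-trien-13-yn-4-ol | C=CC[C@@H](O)/C(C)=C/CC/C(C)=C/CCC#C[Si](C)(C)C | intermediate
8 | (4R,5E,9E)-4-(tert-butyldimethylsilyloxy)-5,9-dimethyl-14-(trimethylsilyl)tetradeca-1,5,9-trien-13-yne | C=CC[C@@H](O[Si](C)(C)C(C)(C)C)/C(C)=C/CC/C(C)=C/CCC#C[Si](C)(C)C | intermediate
9 | 9-[(4R,5E,9E)-4-(tert-butyldimethylsilyloxy)-5,9-dimethyl-14-(trimethylsilyl)tetradeca-5,9-dien-13-yn-1-yl]-9-borabicyclo[3.3.1]nonane | C(CC[C@@H](O[Si](C)(C)C(C)(C)C)/C(C)=C/CC/C(C)=C/CCC#C[Si](C)(C)C)B1C2CCCC1CCC2 | intermediate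
10 | (4R,5E,9E)-4-(tert-butyldimethylsilyloxy)-5,9-dimethyltetradeca-5,9-dien-13-yn-1-ol | OCCC[C@@H](O[Si](C)(C)C(C)(C)C)/C(C)=C/CC/C(C)=C/CCC#C | intermediate
11 | (4R,5E,9E)-4-(tert-butyldimethylsilyloxy)-5,9-dimethyltetradeca-5,9-dien-13-ynoic acid | OC(=O)CC[C@@H](O[Si](C)(C)C(C)(C)C)/C(C)=C/CC/C(C)=C/CCC#C | intermediate
12 | (S)-4-benzyl-2-oxazolidinone | O=C1N[C@@H](Cc2ccccc2)CO1 | starting material
13 | (4R,5E,9E)-4-(tert-butyldimethylsilyloxy)-5,9-dimethyltetradeca-5,9-dien-13-ynoic pivalic anhydride | CC(C)(C)C(=O)OC(=O)CC[C@@H](O[Si](C)(C)C(C)(C)C)/C(C)=C/CC/C(C)=C/CCC#C | intermediate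
14 | (S)-4-benzyl-3-[(4R,5E,9E)-4-(tert-butyldimethylsilyloxy)-5,9-dimethyltetradeca-5,9-dien-13-ynoyl]oxazolidin-2-one | O=C(CC[C@@H](O[Si](C)(C)C(C)(C)C)/C(C)=C/CC/C(C)=C/CCC#C)N1[C@@H](Cc2ccccc2)COC1=O | intermediate
15 | tert-butyl bromoacetate | CC(C)(C)OC(=O)CBr | starting material
16 | tert-butyl (3R,5R,6E,10E)-3-{[(4S)-4-benzyl-2-oxooxazolidin-3-yl]carbonyl}-5-(tert-butyldimethylsilyloxy)-6,10-dimethylpentadeca-6,10-dien-14-ynoate | CC(C)(C)OC(=O)C[C@@H](C[C@@H](O[Si](C)(C)C(C)(C)C)/C(C)=C/CC/C(C)=C/CCC#C)C(=O)N1[C@@H](Cc2ccccc2)COC1=O | intermediate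
17 | tert-butyl (3R,5R,6E,10E)-5-(tert-butyldimethylsilyloxy)-3-(hydroxymethyl)-6,10-dimethylpentadeca-6,10-dien-14-ynoate | CC(C)(C)OC(=O)C[C@H](CO)C[C@@H](O[Si](C)(C)C(C)(C)C)/C(C)=C/CC/C(C)=C/CCC#C | intermediate
18 | tert-butyl (3R,5R,6E,10E)-5-(tert-butyldimethylsilyloxy)-3-formyl-6,10-dimethylpentadeca-6,10-dien-14-ynoate | CC(C)(C)OC(=O)C[C@H](C=O)C[C@@H](O[Si](C)(C)C(C)(C)C)/C(C)=C/CC/C(C)=C/CCC#C | intermediate
19 | dimethylzinc | C[Zn]C | starting material
20 | tert-butyl 2-[(1R,2R,3E,7E,11E,13R)-13-(tert-butyldimethylsilyloxy)-2-hydroxy-4,8,12-trimethylcyclotetradeca-3,7,11-trien-1-yl]acetate | O[C@H]1/C=C(\C)CC/C=C(\C)CC/C=C(\C)[C@H](O[Si](C)(C)C(C)(C)C)C[C@@H]1CC(=O)OC(C)(C)C | intermediate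
21 | {(1R,2R,3E,7E,11E,13R)-13-(tert-butyldimethylsilyloxy)-2-hydroxy-4,8,12-trimethylcyclotetradeca-3,7,11-trien-1-yl}acetic acid γ-lactone, trans-fused | C1C(=O)O[C@H]2/C=C(\C)CC/C=C(\C)CC/C=C(\C)[C@H](O[Si](C)(C)C(C)(C)C)C[C@H]12 | intermediate
22 | (15S)-15-[(dimethylamino)methyl] derivative of lactone 21 (aminomethyl group on the lactone α-carbon, trans to the C1–C14 bond) | CN(C)C[C@H]1C(=O)O[C@H]2/C=C(\C)CC/C=C(\C)CC/C=C(\C)[C@H](O[Si](C)(C)C(C)(C)C)C[C@H]12 | intermediate
23 | N-methyl iodide salt of 22 (trimethylammoniomethyl lactone iodide) | C[N+](C)(C)C[C@H]1C(=O)O[C@H]2/C=C(\C)CC/C=C(\C)CC/C=C(\C)[C@H](O[Si](C)(C)C(C)(C)C)C[C@H]12.[I-] | intermediate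
24 | 2-{(1R,2S,3E,7E,11E,13R)-13-(tert-butyldimethylsilyloxy)-2-hydroxy-4,8,12-trimethylcyclotetradeca-3,7,11-trien-1-yl}acrylic acid γ-lactone, trans-fused | C=C1C(=O)O[C@H]2/C=C(\C)CC/C=C(\C)CC/C=C(\C)[C@H](O[Si](C)(C)C(C)(C)C)C[C@H]12 | intermediate
25 | 2-{(1R,2S,3E,7E,11E,13R)-2,13-dihydroxy-4,8,12-trimethylcyclotetradeca-3,7,11-trien-1-yl}acrylic acid γ-lactone (to the C2 oxygen) | C=C1C(=O)O[C@H]2/C=C(\C)CC/C=C(\C)CC/C=C(\C)[C@H](O)C[C@H]12 | intermediate
26 | 2-{(1R,2S,3E,7E,11R,12R,13R)-11,12-epoxy-2,13-dihydroxy-4,8,12-trimethylcyclotetradeca-3,7-dien-1-yl}acrylic acid γ-lactone (to the C2 oxygen) | C=C1C(=O)O[C@H]2/C=C(\C)CC/C=C(\C)CC[C@H]3O[C@]3(C)[C@H](O)C[C@H]12 | intermediate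
27 | 2-{(1R,2S,3E,7E,11R,12S,13S)-13-acetoxy-11,12-epoxy-2-hydroxy-4,8,12-trimethylcyclotetradeca-3,7-dien-1-yl}acrylic acid γ-lactone, trans-fused (CNP0146076.5) | C=C1C(=O)O[C@H]2/C=C(\C)CC/C=C(\C)CC[C@H]3O[C@]3(C)[C@@H](OC(C)=O)C[C@H]12 | target

## Step count and least certain steps

Total step count: 17. Longest linear sequence: 17 steps (from 1 and 2 to 27); the route is fully linear.

**Step 11 (key step, Proposed new method).** The large-ring closure is slow, so alkyne oligomerisation or intermolecular coupling may outrun it, and methyl transfer from zinc may lag behind decomposition of the nickelacycle. Facial selectivity at C2 may also be incomplete, because the two arms on C1 are of similar size.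

Fallback by known chemistry, setting out from 10 and returning at 20: Negishi carboalumination of the terminal alkyne of 10 (AlMe3, Cp2ZrCl2, CH2Cl2; then I2) should give the (E)-iodoalkene alcohol F1 with C18 already in place. The operations of steps 6–10, applied unchanged, would lead through acid F2, acyl oxazolidinone F3, alkylated imide F4 and hydroxy ester F5 to iodo aldehyde F6. An intramolecular Nozaki–Hiyama–Kishi reaction (CrCl2, NiCl2 cat., DMSO/THF, high dilution) would then close C2–C3 to 20. If either closure gives poor selectivity at C2, the epimer mixture is oxidised with Dess–Martin periodinane to enone F7. F7 is reduced with (S)-1-methyl-3,3-diphenyltetrahydro-1H,3H-pyrrolo[1,2-c][1,3,2]oxazaborole and BH3·SMe2 (CBS reduction), which should give the 2R carbinol 20 if the trisubstituted alkenyl arm acts as the larger group.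

**Step 12 (lactonisation).** Acyl transfer to the hindered tert-butyl ester may be sluggish, and this would give the alkoxide time for silyl migration from the C13 oxygen to the C2 oxygen.

Fallback, setting out from 20 and returning at 21: the tert-butyl ester is cleaved under buffered silyl triflate conditions (TMSOTf, 2,6-lutidine, CH2Cl2, 0 °C; then aqueous citric acid) to hydroxy acid F8. F8 should close on its own or on carboxyl activation (EDC·HCl, 4-(dimethylamino)pyridine, CH2Cl2), again with retention at C2.

**Step 16 (directed epoxidation).** The conformation of the 14-membered ring may override the local allylic-strain preference and lower facial selectivity. Competing oxidation of the allylic alcohol to the enone is also possible.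

Fallback, setting out from 25 and returning at 26 with no new compound: Sharpless asymmetric epoxidation with Ti(OiPr)4, D-(−)-diisopropyl tartrate and t-BuOOH (4 Å sieves, CH2Cl2, −20 °C). This tartrate is the matched partner of the 13R carbinol, so catalyst control and the erythro preference act in the same direction.

**Step 17 (Mitsunobu inversion).** Displacement at C13 is slowed by the fully substituted C12. This leaves room for elimination, for epoxide participation, or for phosphine addition to the methylene lactone.

Fallback, setting out from 26 and returning at 27: the alcohol is converted into chloromethanesulfonate F9 (ClCH2SO2Cl, pyridine, CH2Cl2, 0 °C) and displaced with CsOAc and 18-crown-6 in toluene at 60–80 °C. This gives the inverted acetate by SN2 without any phosphine.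

## Further compounds

F1 | step 11 | (4R,5E,9E,13E)-4-(tert-butyldimethylsilyloxy)-14-iodo-5,9,13-trimethyltetradeca-5,9,13-trien-1-ol | OCCC[C@@H](O[Si](C)(C)C(C)(C)C)/C(C)=C/CC/C(C)=C/CC/C(C)=C/I
F2 | step 11 | (4R,5E,9E,13E)-4-(tert-butyldimethylsilyloxy)-14-iodo-5,9,13-trimethyltetradeca-5,9,13-trienoic acid | OC(=O)CC[C@@H](O[Si](C)(C)C(C)(C)C)/C(C)=C/CC/C(C)=C/CC/C(C)=C/I
F3 | step 11 | (S)-4-benzyl-3-[(4R,5E,9E,13E)-4-(tert-butyldimethylsilyloxy)-14-iodo-5,9,13-trimethyltetradeca-5,9,13-trienoyl]oxazolidin-2-one | O=C(CC[C@@H](O[Si](C)(C)C(C)(C)C)/C(C)=C/CC/C(C)=C/CC/C(C)=C/I)N1[C@@H](Cc2ccccc2)COC1=O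
F4 | step 11 | tert-butyl (3R,5R,6E,10E,14E)-3-{[(4S)-4-benzyl-2-oxooxazolidin-3-yl]carbonyl}-5-(tert-butyldimethylsilyloxy)-15-iodo-6,10,14-trimethylpentadeca-6,10,14-trienoate | CC(C)(C)OC(=O)C[C@@H](C[C@@H](O[Si](C)(C)C(C)(C)C)/C(C)=C/CC/C(C)=C/CC/C(C)=C/I)C(=O)N1[C@@H](Cc2ccccc2)COC1=O
F5 | step 11 | tert-butyl (3R,5R,6E,10E,14E)-5-(tert-butyldimethylsilyloxy)-3-(hydroxymethyl)-15-iodo-6,10,14-trimethylpentadeca-6,10,14-trienoate | CC(C)(C)OC(=O)C[C@H](CO)C[C@@H](O[Si](C)(C)C(C)(C)C)/C(C)=C/CC/C(C)=C/CC/C(C)=C/I
F6 | step 11 | tert-butyl (3R,5R,6E,10E,14E)-5-(tert-butyldimethylsilyloxy)-3-formyl-15-iodo-6,10,14-trimethylpentadeca-6,10,14-trienoate | CC(C)(C)OC(=O)C[C@H](C=O)C[C@@H](O[Si](C)(C)C(C)(C)C)/C(C)=C/CC/C(C)=C/CC/C(C)=C/I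
F7 | step 11 | tert-butyl 2-[(1R,3E,7E,11E,13R)-13-(tert-butyldimethylsilyloxy)-4,8,12-trimethyl-2-oxocyclotetradeca-3,7,11-trien-1-yl]acetate | O=C1/C=C(\C)CC/C=C(\C)CC/C=C(\C)[C@H](O[Si](C)(C)C(C)(C)C)C[C@@H]1CC(=O)OC(C)(C)C
F8 | step 12 | 2-[(1R,2R,3E,7E,11E,13R)-13-(tert-butyldimethylsilyloxy)-2-hydroxy-4,8,12-trimethylcyclotetradeca-3,7,11-trien-1-yl]acetic acid | O[C@H]1/C=C(\C)CC/C=C(\C)CC/C=C(\C)[C@H](O[Si](C)(C)C(C)(C)C)C[C@@H]1CC(=O)O
F0 | step 16 | none | none
F9 | step 17 | 13-O-chloromethanesulfonate of epoxy alcohol 26 (C13 configuration unchanged) | C=C1C(=O)O[C@H]2/C=C(\C)CC/C=C(\C)CC[C@H]3O[C@]3(C)[C@H](OS(=O)(=O)CCl)C[C@H]12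
A1 | alternative 1 | (1E,3E)-4-acetoxy-1-(tert-butyldimethylsilyloxy)-3-methylbuta-1,3-diene | CC(=O)O/C=C(\C)/C=C/O[Si](C)(C)C(C)(C)C
A2 | alternative 1 | methyl vinyl ketone | CC(=O)C=C
A3 | alternative 1 | all-cis 1-acetyl-5-acetoxy-2-(tert-butyldimethylsilyloxy)-4-methylcyclohex-3-ene (enantiomer as in the SMILES) | CC(=O)[C@H]1C[C@@H](OC(C)=O)C(C)=C[C@H]1O[Si](C)(C)C(C)(C)C
A4 | alternative 2 | (3E,7E,11E)-13-(tert-butyldimethylsilyloxy)-1-ethynyl-4,8,12-trimethylcyclotetradeca-3,7,11-trien-2-ol, 1,2-trans (configuration as in the SMILES) | O[C@H]1/C=C(\C)CC/C=C(\C)CC/C=C(\C)[C@H](O[Si](C)(C)C(C)(C)C)C[C@@H]1C#C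
A5 | alternative 2 | triene α-methylene lactone C13 tert-butyldimethylsilyl ether (identical with 24) | C=C1C(=O)O[C@H]2/C=C(\C)CC/C=C(\C)CC/C=C(\C)[C@H](O[Si](C)(C)C(C)(C)C)C[C@H]12
A6 | alternative 3 | 14-membered C11≡C12 cycloalkyne α-methylene lactone, C13 triethylsilyl ether (13R) | C=C1C(=O)O[C@H]2/C=C(\C)CC/C=C(\C)CCC#C[C@H](O[Si](CC)(CC)CC)C[C@H]12
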